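**Plan**
- Retrosynthesis: the pyranone ring holds an α-ketol, C3(OH)–C4(=O). C4 sits on A-ring carbon C4a; C3 carries the B ring and is tied through C2–O1 to A-ring carbon C8a. This is a benzoin retron, so C3–C4 is cut first, then the aryl ether bond O1–C2, then the two aryl–prenyl bonds, the A-ring formyl C–C bond and the B-ring aryl–acyl bond.
- Forward: a prenylated salicylaldehyde (A ring, from phloroglucinol) and a prenylated α-chloroacetophenone (B ring, from 4-bromo-3-methoxyphenol) are made by directed metalation and joined by O-alkylation (O1–C2). The pyranone ring, the only ring that is built, closes last by C3–C4 bond formation; the three methoxymethyl ethers are then removed.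
- Stereochemistry: C3 is the only stereocentre. It is set in the ring closure by a chiral triazolylidene catalyst that selects one face of the ketone; C3 bears no hydrogen and is not touched afterwards.

Key step: step 9

The precatalyst C* = cis-2-(pentafluorophenyl)-5a,10b-dihydro-4H,6H-indeno[2,1-b][1,2,4]triazolo[4,3-d][1,4]oxazin-2-ium tetrafluoroborate is used as the single enantiomer that delivers the (3R) ketol; one calibration run settles the choice.

**Step 1**
Reactants: 1 benzene-1,3,5-triol (phloroglucinol)
Product: 2 3,5-bis(methoxymethoxy)phenol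
Conditions: MOMCl (2.1 equiv), i-Pr2NEt, DMF, 0 °C → rt
Reagents that add atoms: chloromethyl methyl ether (MOMCl), COCCl
Why: Williamson-type O-alkylation with the α-chloro ether; the three hydroxyls are equivalent, so two equivalents should give the bis-ether as the main part of a statistical mixture that is separable from the mono- and tris-ethers by chromatography.

**Step 2**
Reactants: 2 3,5-bis(methoxymethoxy)phenol
Product: 3 [3,5-bis(methoxymethoxy)phenoxy]tri(propan-2-yl)silane
Conditions: TIPSCl, imidazole, DMF, rt
Reagents that add atoms: chlorotri(propan-2-yl)silane (TIPSCl), CC(C)[Si](Cl)(C(C)C)C(C)C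
Why: standard phenol silylation; the bulky, non-coordinating silyl ether masks the acidic O–H and leaves the carbon between the two acetal ethers as the only doubly activated site for metalation.

**Step 3**
Reactants: 3 [3,5-bis(methoxymethoxy)phenoxy]tri(propan-2-yl)silane
Product: 6 3,5-bis(methoxymethoxy)-4-(3-methylbut-2-en-1-yl)phenol, via aryllithium 4 (not isolated), via prenylated silyl ether 5 (not isolated)
Conditions: n-BuLi, THF, 0 °C; CuI (10 mol%), prenyl bromide (1.0 equiv), −78 °C → rt; aq NH4Cl; crude, TBAF, THF, 0 °C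
Reagents that add atoms: 1-bromo-3-methylbut-2-ene (prenyl bromide), CC(C)=CCBr
Why: directed ortho-metalation, in which n-BuLi is held by both methoxymethoxy groups and removes the proton between them, followed by copper-catalysed allylic substitution at the primary carbon of prenyl bromide and fluoride cleavage of the Si–O bond of the crude ether.

**Step 4**
Reactants: 6 3,5-bis(methoxymethoxy)-4-(3-methylbut-2-en-1-yl)phenol
Product: 7 6-hydroxy-2,4-bis(methoxymethoxy)-3-(3-methylbut-2-en-1-yl)benzaldehyde
Conditions: MgCl2, Et3N, (CH2O)n, MeCN, 80 °C; aq NH4Cl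
Reagents that add atoms: paraformaldehyde (as formaldehyde), C=O
Why: magnesium-mediated ortho-formylation of a phenol (Casnati–Skattebøl reaction), in which the magnesium phenoxide delivers formaldehyde to the ortho carbon and a second formaldehyde oxidises the benzylic alkoxide; the two ortho positions are equivalent by symmetry, so only one aldehyde can form and the prenyl group necessarily ends para to the free hydroxyl.

**Step 5**
Reactants: 8 4-bromo-3-methoxyphenol
Product: 9 1-bromo-2-methoxy-4-(methoxymethoxy)benzene
Conditions: MOMCl, i-Pr2NEt, CH2Cl2, 0 °C → rt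
Reagents that add atoms: chloromethyl methyl ether (MOMCl), COCCl
Why: Williamson-type O-alkylation of the single phenol; the acetal ether serves both as protecting group and as second directing group for the next metalation.

**Step 6**
Reactants: 9 1-bromo-2-methoxy-4-(methoxymethoxy)benzene
Product: 11 1-bromo-2-methoxy-4-(methoxymethoxy)-3-(3-methylbut-2-en-1-yl)benzene, via aryllithium 10 (not isolated)
Conditions: LDA, THF, −78 °C; CuBr·SMe2 (10 mol%), prenyl bromide, −78 → −20 °C
Reagents that add atoms: 1-bromo-3-methylbut-2-ene (prenyl bromide), CC(C)=CCBr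
Why: deprotonative ortho-metalation with a non-nucleophilic amide base (no bromine–lithium exchange) at the most acidic proton, the one between the methoxy and methoxymethoxy groups; the lithium is meta to bromine so no aryne can form, and copper-catalysed allylation occurs at the primary carbon of prenyl bromide.

**Step 7**
Reactants: 11 1-bromo-2-methoxy-4-(methoxymethoxy)-3-(3-methylbut-2-en-1-yl)benzene
Product: 14 2-chloro-1-[2-methoxy-4-(methoxymethoxy)-3-(3-methylbut-2-en-1-yl)phenyl]ethan-1-one, via aryllithium 12 (not isolated), via lithium hemiaminal adduct 13 (not isolated)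
Conditions: n-BuLi, THF, −78 °C; ClCH2C(O)N(OMe)Me, −78 → −30 °C; aq NH4Cl
Reagents that add atoms: 2-chloro-N-methoxy-N-methylacetamide, CON(C)C(=O)CCl
Why: bromine–lithium exchange outruns any deprotonation at −78 °C, and the aryllithium adds once to the N-methoxy-N-methylamide (Weinreb ketone synthesis) to give a chelated tetrahedral adduct that collapses to the α-chloroketone only on aqueous quench, so neither over-addition nor chloride displacement is expected.

**Step 8**
Reactants: 7 6-hydroxy-2,4-bis(methoxymethoxy)-3-(3-methylbut-2-en-1-yl)benzaldehyde; 14 2-chloro-1-[2-methoxy-4-(methoxymethoxy)-3-(3-methylbut-2-en-1-yl)phenyl]ethan-1-one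
Product: 15 6-{2-[2-methoxy-4-(methoxymethoxy)-3-(3-methylbut-2-en-1-yl)phenyl]-2-oxoethoxy}-2,4-bis(methoxymethoxy)-3-(3-methylbut-2-en-1-yl)benzaldehyde
Conditions: K2CO3, DMF, 0 °C → rt
Reagents that add atoms: none
Why: Williamson ether synthesis, the salicylaldehyde phenoxide displacing the activated primary chloride α to the ketone; room temperature and a mild carbonate base keep the intramolecular aldol condensation to a 2-aroylbenzofuran (Rap–Stoermer pathway) slow.

**Step 9**
Reactants: 15 6-{2-[2-methoxy-4-(methoxymethoxy)-3-(3-methylbut-2-en-1-yl)phenyl]-2-oxoethoxy}-2,4-bis(methoxymethoxy)-3-(3-methylbut-2-en-1-yl)benzaldehyde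
Product: 16 (3R)-3-hydroxy-3-[2-methoxy-4-(methoxymethoxy)-3-(3-methylbut-2-en-1-yl)phenyl]-5,7-bis(methoxymethoxy)-6-(3-methylbut-2-en-1-yl)-2,3-dihydro-4H-chromen-4-one
Conditions: precatalyst C* (20 mol%), i-Pr2NEt (20 mol%), PhMe, 25 °C, Ar
Reagents that add atoms: none
Why: The triazolylidene released from C* adds to the aldehyde carbon (the future C4) and proton transfer gives the Breslow enaminol, an acyl-anion equivalent, whose nucleophilic carbon attacks the tethered aryl ketone carbon (the future C3); proton transfer and loss of the carbene then give the α-ketol. The closest known reaction type is the carbene-catalysed enantioselective intramolecular crossed aldehyde–ketone benzoin reaction of 2-(2-aryl-2-oxoethoxy)benzaldehydes, which gives 3-aryl-3-hydroxychroman-4-ones. The pyranone ring closes in the 6-exo-trig mode, with the ketone C=O exocyclic to the forming ring. The new stereocentre C3 is under catalyst control: the indane-fused backbone shields one face of the enaminol and the enol O–H···O=C hydrogen bond fixes the ketone so that one enantiotopic face is attacked, with the aryl group pointing away from the N-C6F5 ring. The step needs the aldehyde alone to act as acyl donor (the aryl ketone cannot form a Breslow intermediate at a useful rate, and the di-ortho-substituted aldehyde resists intermolecular homo-benzoin coupling) and it needs the base-mediated aldol condensation of the O–CH2–C=O methylene onto the aldehyde to stay slow, which the catalytic amount of a weak amine base in toluene should secure. C3 carries no hydrogen, so the product cannot epimerise by enolisation.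

**Step 10**
Reactants: 16 (3R)-3-hydroxy-3-[2-methoxy-4-(methoxymethoxy)-3-(3-methylbut-2-en-1-yl)phenyl]-5,7-bis(methoxymethoxy)-6-(3-methylbut-2-en-1-yl)-2,3-dihydro-4H-chromen-4-one
Product: 17 (3R)-3,5,7-trihydroxy-3-[4-hydroxy-2-methoxy-3-(3-methylbut-2-en-1-yl)phenyl]-6-(3-methylbut-2-en-1-yl)-2,3-dihydro-4H-chromen-4-one
Conditions: 3 M aq HCl, MeOH–THF, 40 °C, stopped at full conversion
Reagents that add atoms: none
Why: acid-catalysed methanolysis of the three aryl methoxymethyl acetals, the 5-O-acetal peri to the C4 carbonyl going first; the C3 carbinol is α to the carbonyl, which disfavours its ionisation, the ketone is not enolisable, and ring closure of a prenyl group onto a phenol needs stronger acid than this.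

**Compound list**
1 | benzene-1,3,5-triol (phloroglucinol) | Oc1cc(O)cc(O)c1 | starting material
2 | 3,5-bis(methoxymethoxy)phenol | COCOc1cc(O)cc(OCOC)c1 | intermediate
3 | [3,5-bis(methoxymethoxy)phenoxy]tri(propan-2-yl)silane | COCOc1cc(OCOC)cc(O[Si](C(C)C)(C(C)C)C(C)C)c1 | intermediate
4 | [2,6-bis(methoxymethoxy)-4-{[tri(propan-2-yl)silyl]oxy}phenyl]lithium | [Li]c1c(OCOC)cc(O[Si](C(C)C)(C(C)C)C(C)C)cc1OCOC | intermediate
5 | [3,5-bis(methoxymethoxy)-4-(3-methylbut-2-en-1-yl)phenoxy]tri(propan-2-yl)silane | CC(C)=CCc1c(OCOC)cc(O[Si](C(C)C)(C(C)C)C(C)C)cc1OCOC | intermediate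
6 | 3,5-bis(methoxymethoxy)-4-(3-methylbut-2-en-1-yl)phenol | CC(C)=CCc1c(OCOC)cc(O)cc1OCOC | intermediate
7 | 6-hydroxy-2,4-bis(methoxymethoxy)-3-(3-methylbut-2-en-1-yl)benzaldehyde | O=Cc1c(O)cc(OCOC)c(CC=C(C)C)c1OCOC | intermediate
8 | 4-bromo-3-methoxyphenol | COc1cc(O)ccc1Br | starting material
9 | 1-bromo-2-methoxy-4-(methoxymethoxy)benzene | COCOc1ccc(Br)c(OC)c1 | intermediate
10 | [3-bromo-2-methoxy-6-(methoxymethoxy)phenyl]lithium | COCOc1ccc(Br)c(OC)c1[Li] | intermediate
11 | 1-bromo-2-methoxy-4-(methoxymethoxy)-3-(3-methylbut-2-en-1-yl)benzene | COCOc1ccc(Br)c(OC)c1CC=C(C)C | intermediate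
12 | [2-methoxy-4-(methoxymethoxy)-3-(3-methylbut-2-en-1-yl)phenyl]lithium | COCOc1ccc([Li])c(OC)c1CC=C(C)C | intermediate
13 | lithium 2-chloro-1-[methoxy(methyl)amino]-1-[2-methoxy-4-(methoxymethoxy)-3-(3-methylbut-2-en-1-yl)phenyl]ethan-1-olate | COCOc1ccc(C([O-])(CCl)N(C)OC)c(OC)c1CC=C(C)C.[Li+] | intermediate
14 | 2-chloro-1-[2-methoxy-4-(methoxymethoxy)-3-(3-methylbut-2-en-1-yl)phenyl]ethan-1-one | COCOc1ccc(C(=O)CCl)c(OC)c1CC=C(C)C | intermediate
15 | 6-{2-[2-methoxy-4-(methoxymethoxy)-3-(3-methylbut-2-en-1-yl)phenyl]-2-oxoethoxy}-2,4-bis(methoxymethoxy)-3-(3-methylbut-2-en-1-yl)benzaldehyde | O=Cc1c(OCC(=O)c2ccc(OCOC)c(CC=C(C)C)c2OC)cc(OCOC)c(CC=C(C)C)c1OCOC | intermediate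
16 | (3R)-3-hydroxy-3-[2-methoxy-4-(methoxymethoxy)-3-(3-methylbut-2-en-1-yl)phenyl]-5,7-bis(methoxymethoxy)-6-(3-methylbut-2-en-1-yl)-2,3-dihydro-4H-chromen-4-one | COc1c([C@@]2(O)COc3cc(OCOC)c(CC=C(C)C)c(OCOC)c3C2=O)ccc(OCOC)c1CC=C(C)C | intermediate
17 | (3R)-3,5,7-trihydroxy-3-[4-hydroxy-2-methoxy-3-(3-methylbut-2-en-1-yl)phenyl]-6-(3-methylbut-2-en-1-yl)-2,3-dihydro-4H-chromen-4-one | COc1c([C@@]2(O)COc3cc(O)c(CC=C(C)C)c(O)c3C2=O)ccc(O)c1CC=C(C)C | target

Total step count: 10.
Longest linear sequence: 7 steps (steps 1, 2, 3, 4, 8, 9, 10).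

**Steps most likely to fail**

Step 9. The carbene may add only slowly to the electron-rich, di-ortho-oxygenated aldehyde, so that base-mediated aldol condensation towards the benzofuran overtakes the ring closure, or the discrimination between the two faces of the ketone may be insufficient. The fallback sets out from 15 and gives up asymmetric catalysis. The ring is closed with a small, strongly nucleophilic achiral carbene (3-benzyl-5-(2-hydroxyethyl)-4-methylthiazolium chloride, Et3N, t-BuOH, 40 °C) to give the racemic ketol F1. The enantiomers are then separated by preparative chromatography on a chiral stationary phase, and the (3R) enantiomer rejoins the route at 16.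

Step 10. Acid may ionise the tertiary benzylic C3–OH bond, leading to elimination towards the isoflavone or exchange of hydroxyl for methoxy, in competition with cleavage of the three acetals. The fallback sets out from 15 and moves the acid step in front of the ring closure, where no carbinol exists. Treatment of 15 with 3 M aq HCl in MeOH–THF should give the triphenol keto-aldehyde F2. Allyl bromide and K2CO3 in DMF at rt should give the tris(allyl ether) keto-aldehyde F3. The conditions of step 9 should close it to the tris(allyl ether) ketol F4. Palladium-catalysed allyl transfer to morpholine (Pd(PPh3)4, morpholine, THF, rt; Tsuji–Trost deallylation), which leaves C-prenyl groups and the carbinol untouched, should then give 17 under neutral conditions.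

Step 7. The aryllithium may be quenched by proton transfer from the acidic CH2Cl group of the amide, or may attack the C–Cl carbon, instead of transferring the acyl group cleanly. The fallback sets out from 11 and uses no organolithium. Stille coupling with tributyl(1-ethoxyvinyl)stannane (Pd(PPh3)4, PhMe, 100 °C) should give the aryl enol ether F5. NBS in THF–H2O at 0 °C should convert the enol ether, which is far more nucleophilic than the prenyl alkene, into the bromoketone F6. F6 then alkylates 7 under the conditions of step 8, and the route is rejoined at 15.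

**Further compounds**
F1 | step 9 | racemic 3-hydroxy-3-[2-methoxy-4-(methoxymethoxy)-3-(3-methylbut-2-en-1-yl)phenyl]-5,7-bis(methoxymethoxy)-6-(3-methylbut-2-en-1-yl)-2,3-dihydro-4H-chromen-4-one | COc1c(C2(O)COc3cc(OCOC)c(CC=C(C)C)c(OCOC)c3C2=O)ccc(OCOC)c1CC=C(C)C
F2 | step 10 | 2,4-dihydroxy-6-{2-[4-hydroxy-2-methoxy-3-(3-methylbut-2-en-1-yl)phenyl]-2-oxoethoxy}-3-(3-methylbut-2-en-1-yl)benzaldehyde | O=Cc1c(OCC(=O)c2ccc(O)c(CC=C(C)C)c2OC)cc(O)c(CC=C(C)C)c1O
F3 | step 10 | 6-{2-[2-methoxy-3-(3-methylbut-2-en-1-yl)-4-(prop-2-en-1-yloxy)phenyl]-2-oxoethoxy}-3-(3-methylbut-2-en-1-yl)-2,4-bis(prop-2-en-1-yloxy)benzaldehyde | O=Cc1c(OCC(=O)c2ccc(OCC=C)c(CC=C(C)C)c2OC)cc(OCC=C)c(CC=C(C)C)c1OCC=C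
F4 | step 10 | (3R)-3-hydroxy-3-[2-methoxy-3-(3-methylbut-2-en-1-yl)-4-(prop-2-en-1-yloxy)phenyl]-6-(3-methylbut-2-en-1-yl)-5,7-bis(prop-2-en-1-yloxy)-2,3-dihydro-4H-chromen-4-one | COc1c([C@@]2(O)COc3cc(OCC=C)c(CC=C(C)C)c(OCC=C)c3C2=O)ccc(OCC=C)c1CC=C(C)C
F5 | step 7 | 1-(1-ethoxyethenyl)-2-methoxy-4-(methoxymethoxy)-3-(3-methylbut-2-en-1-yl)benzene | COCOc1ccc(C(=C)OCC)c(OC)c1CC=C(C)C
F6 | step 7 | 2-bromo-1-[2-methoxy-4-(methoxymethoxy)-3-(3-methylbut-2-en-1-yl)phenyl]ethan-1-one | COCOc1ccc(C(=O)CBr)c(OC)c1CC=C(C)C
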